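The route rests on deleting C3 from ring C of the luteolin half. C3 is that ring's only CH and lies between aryl-bearing C2 and the C4 carbonyl, so its excision leaves a 2-aryl-3-silyloxybenzofuran whose ring oxygen already sits beside the biaryl carbon (flavone C8). In one operation dichlorocarbene cyclopropanates the furan C2–C3 enol ether bond and the adduct opens to a 3-chloroflavone, forming C2–C3 and C3–C4 and enlarging the furan to ring C without any 6-aryl isomer. The precursor is a hexabenzylated 2,7-diaryl-3-(silyloxy)benzofuran carrying the future flavanone C2 as an inert CH2OTBS group. The (2S)-flavanone is added afterwards by asymmetric oxa-Michael cyclisation.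

Key step: step 9

Remark: the carbon that becomes flavanone C2 is carried through the carbene step as a silyl-protected benzylic alcohol, not as an aldehyde acetal, because the C–H bond of 2-aryl-1,3-dioxolanes is a known site of dichlorocarbene insertion and a free aldehyde would add the trichloromethyl anion.
Remark: compounds 10 and 19 are taken as purchased benzyl ethers (each is otherwise one benzylation from 4-bromocatechol or 2,4,6-trihydroxyacetophenone).
Remark: the thiourea pseudoenantiomer that gives the 2S series in a model cyclisation is the one used in step 14.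

Step 1
Reactants: 1 3-bromo-4,5-dihydroxybenzaldehyde
Product: 2 3,4-bis(benzyloxy)-5-bromobenzaldehyde
Conditions: BnBr, K2CO3, DMF, 60 °C
Reagents that add atoms: benzyl bromide, BrCc1ccccc1
Why: Williamson O-benzylation of both catechol hydroxyls under carbonate conditions, which leave the aldehyde and the aryl bromide untouched.

Step 2
Reactants: 2 3,4-bis(benzyloxy)-5-bromobenzaldehyde
Product: 3 [3,4-bis(benzyloxy)-5-bromophenyl]methanol
Conditions: NaBH4, MeOH/THF, 0 °C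
Reagents that add atoms: none
Why: Borohydride reduction of the aryl aldehyde to the benzylic alcohol; aryl bromide and benzyl ethers are inert.

Step 3
Reactants: 3 [3,4-bis(benzyloxy)-5-bromophenyl]methanol
Product: 4 {[3,4-bis(benzyloxy)-5-bromobenzyl]oxy}(tert-butyl)dimethylsilane
Conditions: TBSCl, imidazole, DMF, rt
Reagents that add atoms: tert-butyldimethylsilyl chloride, CC(C)(C)[Si](C)(C)Cl
Why: Routine silylation of a primary alcohol gives a group that is stable to base and palladium catalysis and has no C–H bond prone to carbene insertion beyond those of the benzyl ethers.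

Step 4
Reactants: 4 {[3,4-bis(benzyloxy)-5-bromobenzyl]oxy}(tert-butyl)dimethylsilane
Product: 5 2-[2,3-bis(benzyloxy)-5-{[(tert-butyldimethylsilyl)oxy]methyl}phenyl]-4,4,5,5-tetramethyl-1,3,2-dioxaborolane
Conditions: B2pin2, Pd(dppf)Cl2, KOAc, dioxane, 90 °C
Reagents that add atoms: bis(pinacolato)diboron, CC1(C)OB(OC1(C)C)B1OC(C)(C)C(C)(C)O1
Why: Miyaura borylation of the aryl bromide; acetate is too weak a base to trigger homocoupling and the ethers survive.

Step 5
Reactants: 6 4,6-dihydroxybenzofuran-3(2H)-one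
Product: 7 4,6-bis(benzyloxy)benzofuran-3(2H)-one
Conditions: BnBr (2.2 equiv), K2CO3, DMF, 50 °C
Reagents that add atoms: benzyl bromide, BrCc1ccccc1
Why: Williamson O-benzylation; gentle warming overcomes chelation of the 4-OH, and limiting the halide keeps the C2 methylene from being alkylated.

Step 6
Reactants: 7 4,6-bis(benzyloxy)benzofuran-3(2H)-one
Product: 8 4,6-bis(benzyloxy)-7-bromobenzofuran-3(2H)-one
Conditions: NBS (1.0 equiv), MeCN, 0 °C to rt, dark
Reagents that add atoms: N-bromosuccinimide, O=C1CCC(=O)N1Br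
Why: Electrophilic aromatic bromination should favour C7, which is activated by O1 and both benzyloxy groups yet less hindered than C5 (flanked by two benzyloxy groups), as in the C8-selective halogenation of 5,7-dialkoxyflavones.

Step 7
Reactants: 8 4,6-bis(benzyloxy)-7-bromobenzofuran-3(2H)-one; 5 2-[2,3-bis(benzyloxy)-5-{[(tert-butyldimethylsilyl)oxy]methyl}phenyl]-4,4,5,5-tetramethyl-1,3,2-dioxaborolane
Product: 9 4,6-bis(benzyloxy)-7-[2,3-bis(benzyloxy)-5-{[(tert-butyldimethylsilyl)oxy]methyl}phenyl]benzofuran-3(2H)-one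
Conditions: Pd(OAc)2, SPhos, K3PO4, toluene/H2O, 80 °C
Reagents that add atoms: none
Why: Suzuki–Miyaura coupling; the dialkylbiarylphosphine copes with the tri-ortho-substituted biaryl and cross-coupling outruns enolate chemistry of the ketone under aqueous phosphate.

Step 8
Reactants: 9 4,6-bis(benzyloxy)-7-[2,3-bis(benzyloxy)-5-{[(tert-butyldimethylsilyl)oxy]methyl}phenyl]benzofuran-3(2H)-one; 10 1,2-bis(benzyloxy)-4-bromobenzene
Product: 12 4,6-bis(benzyloxy)-7-[2,3-bis(benzyloxy)-5-{[(tert-butyldimethylsilyl)oxy]methyl}phenyl]-2-[3,4-bis(benzyloxy)phenyl]-3-[(tert-butyldimethylsilyl)oxy]benzofuran, via lithium enolate 11 (not isolated)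
Conditions: Pd2(dba)3, XPhos, LiN(SiMe3)2 (2.3 equiv), toluene/THF, 60 °C; then TBSOTf, 0 °C
Reagents that add atoms: tert-butyldimethylsilyl trifluoromethanesulfonate, CC(C)(C)[Si](C)(C)OS(=O)(=O)C(F)(F)F
Why: Palladium-catalysed ketone α-arylation (Buchwald–Hartwig type) at C2 gives the more acidic 2-aryl ketone, which rests as its aromatic 3-oxidobenzofuran enolate (blocking a second arylation) and is O-silylated in the same flask, so the air-sensitive 2-aryl ketone is never isolated.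

Step 9
Reactants: 12 4,6-bis(benzyloxy)-7-[2,3-bis(benzyloxy)-5-{[(tert-butyldimethylsilyl)oxy]methyl}phenyl]-2-[3,4-bis(benzyloxy)phenyl]-3-[(tert-butyldimethylsilyl)oxy]benzofuran
Product: 15 5,7-bis(benzyloxy)-8-[2,3-bis(benzyloxy)-5-{[(tert-butyldimethylsilyl)oxy]methyl}phenyl]-2-[3,4-bis(benzyloxy)phenyl]-3-chloro-4H-chromen-4-one, via dichlorocyclopropane adduct 13 (not isolated), via benzopyrylium chloride 14 (not isolated)
Conditions: Cl3CCO2Na (3 equiv, portionwise), DME, 85 °C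
Reagents that add atoms: sodium trichloroacetate, [Na+].[O-]C(=O)C(Cl)(Cl)Cl
Why: Proposed new method: thermal decarboxylation of Cl3CCO2Na releases singlet dichlorocarbene, which adds as an electrophile to the C2–C3 enol ether bond of 12 to give cyclopropane 13; one chloride then ionises in a cyclopropyl-to-allyl opening pushed by the lone pairs of O1 and the silyloxy oxygen, breaking the old C2–C3 bond to give the 3-chloro-4-silyloxybenzopyrylium chloride 14, whose silyl group is taken by chloride to leave the pyranone. The closest known reaction types are the dihalocarbene one-carbon homologation of cyclic silyl enol ethers to 2-halo enones and the Ciamician–Dennstedt-type dihalocarbene expansion of indoles and benzofurans. Ring C results from enlargement of the existing furan (cyclopropanation followed by electrocyclic opening of the fused three-membered ring) rather than from any ring-closing bond to oxygen, so O1 is the benzofuran oxygen already bonded next to the aryl-bearing carbon and a 6-aryl isomer cannot arise. No stereocentre is created. The step needs site selectivity for the furan enol ether bond over the benzenoid rings and the benzylic C–H bonds, and this should follow because that doubly oxygenated alkene is by far the most nucleophilic π system of 12, while the product enone is deactivated towards further carbene addition and no acetal C–H is present.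

Step 10
Reactants: 15 5,7-bis(benzyloxy)-8-[2,3-bis(benzyloxy)-5-{[(tert-butyldimethylsilyl)oxy]methyl}phenyl]-2-[3,4-bis(benzyloxy)phenyl]-3-chloro-4H-chromen-4-one
Product: 17 5,7-bis(benzyloxy)-8-[2,3-bis(benzyloxy)-5-(hydroxymethyl)phenyl]-2-[3,4-bis(benzyloxy)phenyl]-4H-chromen-4-one, via silyl ether flavone 16 (not isolated)
Conditions: Pd(OAc)2, XPhos, HCO2Na, DMF, 80 °C; then Bu4NF, THF, rt
Reagents that add atoms: none
Why: Palladium-catalysed formate hydrodehalogenation (oxidative addition into the activated C3–Cl bond of the α-chloro enone, formate decarboxylation to a palladium hydride, reductive elimination) leaves benzyl ethers intact under homogeneous conditions, and fluoride then cleaves the primary silyl ether.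

Step 11
Reactants: 17 5,7-bis(benzyloxy)-8-[2,3-bis(benzyloxy)-5-(hydroxymethyl)phenyl]-2-[3,4-bis(benzyloxy)phenyl]-4H-chromen-4-one
Product: 18 3,4-bis(benzyloxy)-5-{5,7-bis(benzyloxy)-2-[3,4-bis(benzyloxy)phenyl]-4-oxo-4H-chromen-8-yl}benzaldehyde
Conditions: MnO2 (activated, excess), CH2Cl2, rt
Reagents that add atoms: none
Why: MnO2 oxidises the electron-rich benzylic alcohol selectively to the aldehyde without touching benzyl ethers or the flavone.

Step 12
Reactants: 19 1-[2,4-bis(benzyloxy)-6-hydroxyphenyl]ethan-1-one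
Product: 20 tert-butyl 3-[2,4-bis(benzyloxy)-6-hydroxyphenyl]-3-oxopropanoate
Conditions: LiN(SiMe3)2 (3.3 equiv), THF, −78 °C; Boc2O, −78 to 0 °C; NH4Cl (aq)
Reagents that add atoms: di-tert-butyl dicarbonate, CC(C)(C)OC(=O)OC(=O)OC(C)(C)C
Why: Claisen-type C-acylation of the phenoxide/enolate dianion with Boc2O, the third equivalent of base absorbing the acidic β-ketoester proton; any O-Boc phenol would converge by Baker–Venkataraman-type acyl transfer.

Step 13
Reactants: 18 3,4-bis(benzyloxy)-5-{5,7-bis(benzyloxy)-2-[3,4-bis(benzyloxy)phenyl]-4-oxo-4H-chromen-8-yl}benzaldehyde; 20 tert-butyl 3-[2,4-bis(benzyloxy)-6-hydroxyphenyl]-3-oxopropanoate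
Product: 21 tert-butyl 2-[2,4-bis(benzyloxy)-6-hydroxybenzoyl]-3-[3,4-bis(benzyloxy)-5-{5,7-bis(benzyloxy)-2-[3,4-bis(benzyloxy)phenyl]-4-oxo-4H-chromen-8-yl}phenyl]prop-2-enoate (alkene geometry not controlled)
Conditions: piperidine (cat.), AcOH (cat.), toluene, 4 Å sieves, rt
Reagents that add atoms: none
Why: Knoevenagel condensation of the aryl aldehyde with the β-ketoester; the bulky tert-butyl ester should hold back premature racemic ring closure of the free phenol.

Step 14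
Reactants: 21 tert-butyl 2-[2,4-bis(benzyloxy)-6-hydroxybenzoyl]-3-[3,4-bis(benzyloxy)-5-{5,7-bis(benzyloxy)-2-[3,4-bis(benzyloxy)phenyl]-4-oxo-4H-chromen-8-yl}phenyl]prop-2-enoate
Product: 23 (2S)-5,7-bis(benzyloxy)-2-[3,4-bis(benzyloxy)-5-{5,7-bis(benzyloxy)-2-[3,4-bis(benzyloxy)phenyl]-4-oxo-4H-chromen-8-yl}phenyl]chroman-4-one, via flavanone-3-carboxylate 22 (not isolated)
Conditions: 9-amino-9-deoxy-epi-quinidine- or 9-amino-9-deoxy-epi-quinine-derived 3,5-bis(trifluoromethyl)phenyl thiourea (10 mol%, the pseudoenantiomer that leads to the 2S series), toluene, −25 °C; then TsOH·H2O, 80 °C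
Reagents that add atoms: none
Why: Bifunctional thiourea/tertiary-amine catalysis of the intramolecular oxa-Michael addition (thiourea binds the β-ketoester, the quinuclidine activates the phenol) should set C2 as S under catalyst control, and acid then cleaves the tert-butyl ester and decarboxylates the β-keto acid without touching C2.

Step 15
Reactants: 23 (2S)-5,7-bis(benzyloxy)-2-[3,4-bis(benzyloxy)-5-{5,7-bis(benzyloxy)-2-[3,4-bis(benzyloxy)phenyl]-4-oxo-4H-chromen-8-yl}phenyl]chroman-4-one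
Product: 24 (2S)-2-{3-[2-(3,4-dihydroxyphenyl)-5,7-dihydroxy-4-oxo-4H-chromen-8-yl]-4,5-dihydroxyphenyl}-5,7-dihydroxychroman-4-one
Conditions: H2 (1 atm), Pd/C, THF/MeOH, rt
Reagents that add atoms: none
Why: Catalytic hydrogenolysis of all eight benzyl aryl ethers under neutral conditions, which should leave the flavone, the flavanone C2–O bond and the C2 configuration intact.

Compound list

1 | 3-bromo-4,5-dihydroxybenzaldehyde | O=Cc1cc(O)c(O)c(Br)c1 | starting material
2 | 3,4-bis(benzyloxy)-5-bromobenzaldehyde | O=Cc1cc(OCc2ccccc2)c(OCc2ccccc2)c(Br)c1 | intermediate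
3 | [3,4-bis(benzyloxy)-5-bromophenyl]methanol | OCc1cc(OCc2ccccc2)c(OCc2ccccc2)c(Br)c1 | intermediate
4 | {[3,4-bis(benzyloxy)-5-bromobenzyl]oxy}(tert-butyl)dimethylsilane | CC(C)(C)[Si](C)(C)OCc1cc(OCc2ccccc2)c(OCc2ccccc2)c(Br)c1 | intermediate
5 | 2-[2,3-bis(benzyloxy)-5-{[(tert-butyldimethylsilyl)oxy]methyl}phenyl]-4,4,5,5-tetramethyl-1,3,2-dioxaborolane | CC(C)(C)[Si](C)(C)OCc1cc(OCc2ccccc2)c(OCc2ccccc2)c(B2OC(C)(C)C(C)(C)O2)c1 | intermediate
6 | 4,6-dihydroxybenzofuran-3(2H)-one | O=C1COc2cc(O)cc(O)c12 | starting material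
7 | 4,6-bis(benzyloxy)benzofuran-3(2H)-one | O=C1COc2cc(OCc3ccccc3)cc(OCc3ccccc3)c12 | intermediate
8 | 4,6-bis(benzyloxy)-7-bromobenzofuran-3(2H)-one | O=C1COc2c(Br)c(OCc3ccccc3)cc(OCc3ccccc3)c12 | intermediate
9 | 4,6-bis(benzyloxy)-7-[2,3-bis(benzyloxy)-5-{[(tert-butyldimethylsilyl)oxy]methyl}phenyl]benzofuran-3(2H)-one | O=C1COc2c(-c3cc(CO[Si](C)(C)C(C)(C)C)cc(OCc4ccccc4)c3OCc5ccccc5)c(OCc6ccccc6)cc(OCc7ccccc7)c12 | intermediate
10 | 1,2-bis(benzyloxy)-4-bromobenzene | Brc1ccc(OCc2ccccc2)c(OCc2ccccc2)c1 | starting material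
11 | lithium 4,6-bis(benzyloxy)-7-[2,3-bis(benzyloxy)-5-{[(tert-butyldimethylsilyl)oxy]methyl}phenyl]-2-[3,4-bis(benzyloxy)phenyl]benzofuran-3-olate (enolate of the 2-aryl ketone) | [Li+].[O-]c1c(-c2ccc(OCc3ccccc3)c(OCc3ccccc3)c2)oc2c(-c3cc(CO[Si](C)(C)C(C)(C)C)cc(OCc4ccccc4)c3OCc5ccccc5)c(OCc6ccccc6)cc(OCc7ccccc7)c12 | intermediate (not isolated)
12 | 4,6-bis(benzyloxy)-7-[2,3-bis(benzyloxy)-5-{[(tert-butyldimethylsilyl)oxy]methyl}phenyl]-2-[3,4-bis(benzyloxy)phenyl]-3-[(tert-butyldimethylsilyl)oxy]benzofuran | CC(C)(C)[Si](C)(C)Oc1c(-c2ccc(OCc3ccccc3)c(OCc3ccccc3)c2)oc2c(-c3cc(CO[Si](C)(C)C(C)(C)C)cc(OCc4ccccc4)c3OCc5ccccc5)c(OCc6ccccc6)cc(OCc7ccccc7)c12 | intermediate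
13 | 1,1-dichloro-1a-[3,4-bis(benzyloxy)phenyl]-6b-[(tert-butyldimethylsilyl)oxy]-1a,6b-dihydro-1H-cyclopropa[b]benzofuran carrying the 4,6-bis(benzyloxy) and 7-aryl groups of 12 (racemic, cis-fused) | CC(C)(C)[Si](C)(C)OC12C(Cl)(Cl)C1(c1ccc(OCc3ccccc3)c(OCc3ccccc3)c1)Oc1c(-c3cc(CO[Si](C)(C)C(C)(C)C)cc(OCc4ccccc4)c3OCc5ccccc5)c(OCc6ccccc6)cc(OCc7ccccc7)c12 | intermediate (not isolated)
14 | 5,7-bis(benzyloxy)-8-[2,3-bis(benzyloxy)-5-{[(tert-butyldimethylsilyl)oxy]methyl}phenyl]-2-[3,4-bis(benzyloxy)phenyl]-4-[(tert-butyldimethylsilyl)oxy]-3-chlorochromenylium chloride | [Cl-].CC(C)(C)[Si](C)(C)Oc1c(Cl)c(-c2ccc(OCc3ccccc3)c(OCc3ccccc3)c2)[o+]c2c(-c3cc(CO[Si](C)(C)C(C)(C)C)cc(OCc4ccccc4)c3OCc5ccccc5)c(OCc6ccccc6)cc(OCc7ccccc7)c12 | intermediate (not isolated)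
15 | 5,7-bis(benzyloxy)-8-[2,3-bis(benzyloxy)-5-{[(tert-butyldimethylsilyl)oxy]methyl}phenyl]-2-[3,4-bis(benzyloxy)phenyl]-3-chloro-4H-chromen-4-one | O=c1c(Cl)c(-c2ccc(OCc3ccccc3)c(OCc3ccccc3)c2)oc2c(-c3cc(CO[Si](C)(C)C(C)(C)C)cc(OCc4ccccc4)c3OCc5ccccc5)c(OCc6ccccc6)cc(OCc7ccccc7)c12 | intermediate
16 | 5,7-bis(benzyloxy)-8-[2,3-bis(benzyloxy)-5-{[(tert-butyldimethylsilyl)oxy]methyl}phenyl]-2-[3,4-bis(benzyloxy)phenyl]-4H-chromen-4-one | O=c1cc(-c2ccc(OCc3ccccc3)c(OCc3ccccc3)c2)oc2c(-c3cc(CO[Si](C)(C)C(C)(C)C)cc(OCc4ccccc4)c3OCc5ccccc5)c(OCc6ccccc6)cc(OCc7ccccc7)c12 | intermediate (not isolated)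
17 | 5,7-bis(benzyloxy)-8-[2,3-bis(benzyloxy)-5-(hydroxymethyl)phenyl]-2-[3,4-bis(benzyloxy)phenyl]-4H-chromen-4-one | O=c1cc(-c2ccc(OCc3ccccc3)c(OCc3ccccc3)c2)oc2c(-c3cc(CO)cc(OCc4ccccc4)c3OCc5ccccc5)c(OCc6ccccc6)cc(OCc7ccccc7)c12 | intermediate
18 | 3,4-bis(benzyloxy)-5-{5,7-bis(benzyloxy)-2-[3,4-bis(benzyloxy)phenyl]-4-oxo-4H-chromen-8-yl}benzaldehyde | O=c1cc(-c2ccc(OCc3ccccc3)c(OCc3ccccc3)c2)oc2c(-c3cc(C=O)cc(OCc4ccccc4)c3OCc5ccccc5)c(OCc6ccccc6)cc(OCc7ccccc7)c12 | intermediate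
19 | 1-[2,4-bis(benzyloxy)-6-hydroxyphenyl]ethan-1-one | CC(=O)c1c(O)cc(OCc2ccccc2)cc1OCc1ccccc1 | starting material
20 | tert-butyl 3-[2,4-bis(benzyloxy)-6-hydroxyphenyl]-3-oxopropanoate | CC(C)(C)OC(=O)CC(=O)c1c(O)cc(OCc2ccccc2)cc1OCc1ccccc1 | intermediate
21 | tert-butyl 2-[2,4-bis(benzyloxy)-6-hydroxybenzoyl]-3-[3,4-bis(benzyloxy)-5-{5,7-bis(benzyloxy)-2-[3,4-bis(benzyloxy)phenyl]-4-oxo-4H-chromen-8-yl}phenyl]prop-2-enoate (E/Z mixture) | CC(C)(C)OC(=O)C(=Cc1cc(OCc2ccccc2)c(OCc2ccccc2)c(-c2c(OCc3ccccc3)cc(OCc3ccccc3)c3c(=O)cc(-c4ccc(OCc5ccccc5)c(OCc5ccccc5)c4)oc23)c1)C(=O)c1c(O)cc(OCc2ccccc2)cc1OCc1ccccc1 | intermediate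
22 | tert-butyl (2S)-5,7-bis(benzyloxy)-2-[3,4-bis(benzyloxy)-5-{5,7-bis(benzyloxy)-2-[3,4-bis(benzyloxy)phenyl]-4-oxo-4H-chromen-8-yl}phenyl]-4-oxochromane-3-carboxylate (C3 epimers) | O=C1C(C(=O)OC(C)(C)C)[C@@H](c2cc(OCc3ccccc3)c(OCc3ccccc3)c(-c3c(OCc4ccccc4)cc(OCc4ccccc4)c4c(=O)cc(-c5ccc(OCc6ccccc6)c(OCc6ccccc6)c5)oc34)c2)Oc2cc(OCc3ccccc3)cc(OCc3ccccc3)c21 | intermediate (not isolated)
23 | (2S)-5,7-bis(benzyloxy)-2-[3,4-bis(benzyloxy)-5-{5,7-bis(benzyloxy)-2-[3,4-bis(benzyloxy)phenyl]-4-oxo-4H-chromen-8-yl}phenyl]chroman-4-one | O=C1C[C@@H](c2cc(OCc3ccccc3)c(OCc3ccccc3)c(-c3c(OCc4ccccc4)cc(OCc4ccccc4)c4c(=O)cc(-c5ccc(OCc6ccccc6)c(OCc6ccccc6)c5)oc34)c2)Oc2cc(OCc3ccccc3)cc(OCc3ccccc3)c21 | intermediate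
24 | (2S)-2-{3-[2-(3,4-dihydroxyphenyl)-5,7-dihydroxy-4-oxo-4H-chromen-8-yl]-4,5-dihydroxyphenyl}-5,7-dihydroxychroman-4-one | O=C1C[C@@H](c2cc(O)c(O)c(-c3c(O)cc(O)c4c(=O)cc(-c5ccc(O)c(O)c5)oc34)c2)Oc2cc(O)cc(O)c21 | target

Total step count: 15. Longest linear sequence: 12 steps (steps 1–4, 7–11, 13–15).

Steps most likely to fail

Step 9. Carbene addition to the hindered, tetrasubstituted enol ether may be slow, or be diverted by desilylation or by C–H insertion, so that ring expansion stalls or gives mixtures. The fallback uses known chemistry and sets out from boronate 5. Commercial luteolin F1 would be perbenzylated (BnBr, K2CO3, DMF, 80 °C) to 5,7,3',4'-tetra-O-benzylluteolin F2. Electrophilic iodination (I2, AgO2CCF3, CH2Cl2), which is C8-selective in fully alkylated 5,7-dioxygenated flavones, should give 8-iodo-5,7,3',4'-tetra-O-benzylluteolin F3. Suzuki–Miyaura coupling of that iodide with 5 (Pd(OAc)2, SPhos, K3PO4, toluene/H2O) would give 16, where the fallback rejoins the route at the fluoride treatment of step 10.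

Step 8. A second arylation, reduction of the aryl bromide, aerobic oxidation of the 2-aryl enolate before it is trapped, or incomplete silylation at the crowded oxygen could erode the one-flask sequence. The fallback sets out from 9, which would be silylated first (TBSOTf, Et3N, CH2Cl2) to 4,6-bis(benzyloxy)-7-aryl-3-[(tert-butyldimethylsilyl)oxy]benzofuran F4. Deprotonation at C2 with LiN(iPr)2 at −78 °C and transmetalation with ZnCl2 would give the 2-benzofuranylzinc chloride F5. Negishi coupling of this with 10 (Pd(OAc)2, SPhos, THF, 40 °C) would give 12 directly.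

Step 14. Enantioselectivity may be insufficient with the 6'-alkoxy aryl ketone, or the ee may be eroded by a racemic background cyclisation during or after the Knoevenagel step. The fallback sets out from aldehyde 18 and acetophenone 19. Claisen–Schmidt condensation (KOH, EtOH/THF, rt) would give the (E)-2'-hydroxychalcone F6. Cyclisation with NaOAc in refluxing EtOH would give the racemic octabenzyl flavanone F7, which would be resolved by preparative chiral-phase HPLC to return to the route at 23.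

Further compounds

F1 | step 9 | luteolin | O=c1cc(-c2ccc(O)c(O)c2)oc2cc(O)cc(O)c12
F2 | step 9 | 5,7,3',4'-tetra-O-benzylluteolin | O=c1cc(-c2ccc(OCc3ccccc3)c(OCc3ccccc3)c2)oc2cc(OCc3ccccc3)cc(OCc3ccccc3)c12
F3 | step 9 | 8-iodo-5,7,3',4'-tetra-O-benzylluteolin | O=c1cc(-c2ccc(OCc3ccccc3)c(OCc3ccccc3)c2)oc2c(I)c(OCc3ccccc3)cc(OCc3ccccc3)c12
F4 | step 8 | 4,6-bis(benzyloxy)-7-[2,3-bis(benzyloxy)-5-{[(tert-butyldimethylsilyl)oxy]methyl}phenyl]-3-[(tert-butyldimethylsilyl)oxy]benzofuran | CC(C)(C)[Si](C)(C)Oc1coc2c(-c3cc(CO[Si](C)(C)C(C)(C)C)cc(OCc4ccccc4)c3OCc5ccccc5)c(OCc6ccccc6)cc(OCc7ccccc7)c12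
F5 | step 8 | {4,6-bis(benzyloxy)-7-[2,3-bis(benzyloxy)-5-{[(tert-butyldimethylsilyl)oxy]methyl}phenyl]-3-[(tert-butyldimethylsilyl)oxy]benzofuran-2-yl}zinc chloride | CC(C)(C)[Si](C)(C)Oc1c([Zn]Cl)oc2c(-c3cc(CO[Si](C)(C)C(C)(C)C)cc(OCc4ccccc4)c3OCc5ccccc5)c(OCc6ccccc6)cc(OCc7ccccc7)c12
F6 | step 14 | (E)-1-[2,4-bis(benzyloxy)-6-hydroxyphenyl]-3-[3,4-bis(benzyloxy)-5-{5,7-bis(benzyloxy)-2-[3,4-bis(benzyloxy)phenyl]-4-oxo-4H-chromen-8-yl}phenyl]prop-2-en-1-one | O=C(/C=C/c1cc(OCc2ccccc2)c(OCc2ccccc2)c(-c2c(OCc3ccccc3)cc(OCc3ccccc3)c3c(=O)cc(-c4ccc(OCc5ccccc5)c(OCc5ccccc5)c4)oc23)c1)c1c(O)cc(OCc2ccccc2)cc1OCc1ccccc1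
F7 | step 14 | racemic 5,7-bis(benzyloxy)-2-[3,4-bis(benzyloxy)-5-{5,7-bis(benzyloxy)-2-[3,4-bis(benzyloxy)phenyl]-4-oxo-4H-chromen-8-yl}phenyl]chroman-4-one | O=C1CC(c2cc(OCc3ccccc3)c(OCc3ccccc3)c(-c3c(OCc4ccccc4)cc(OCc4ccccc4)c4c(=O)cc(-c5ccc(OCc6ccccc6)c(OCc6ccccc6)c5)oc34)c2)Oc2cc(OCc3ccccc3)cc(OCc3ccccc3)c21
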